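**Plan**

- Numbering: C1 quaternary carbinol, C7 its CH2OBz carbon, C2 CHOH, C3 CHOBz, C4 allylic CHOH, C5=C6 alkene; β is the face of the three free hydroxyls.
- Enabling feature: C1 of the six-membered carbocycle carries OH and the one-carbon branch C7, which is the ipso carbon of benzoic acid after ipso,ortho-cis-dihydroxylation. Ring carbons C1–C6 are the arene carbons, and the natural diol enantiomer fits when its secondary carbinol is C6.
- Retrosynthetic cuts, in order: C3–O(benzoate) back to a 2β,3β-epoxide; C4-OH/C5=C6 back to a C6 ketone with a 4β,5β-epoxide; the four epoxide C–O bonds; the O7–benzoyl bond and C7 back to CO2H; last, C1–O and C6–O back to the arene.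
- Forward order: no ring is built, the benzene ring becomes the cyclohexene. Enzymatic dihydroxylation, C4=C5 epoxidation, CO2H to CH2OBz, C2=C3 epoxidation, C6 oxidation and Wharton transposition, benzoate opening at C3.
- Stereochemistry: C1 (and the temporary C6 centre) from the enzyme; C4 and C2 from hydroxyl-directed β-epoxidations steered by C6-OH and C1-OH; C3 by SN2 inversion in the epoxide opening.

Key step: step 1

Remark: the whole-cell catalyst is assumed to be the dehydrogenase-deficient strain Cupriavidus necator B9, whose benzoate 1,2-dioxygenase gives the (1S,2R)-diol. All locants and α/β descriptors below use the target numbering given above.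

**Route**

Step 1
Reactants: 1 benzoic acid (fed as its sodium salt)
Product: 2 (1S,2R)-1,2-dihydroxycyclohexa-3,5-diene-1-carboxylic acid (1β,6β-dihydroxycyclohexa-2,4-diene-1α-carboxylic acid in target numbering)
Conditions: Cupriavidus necator B9 whole cells, PhCO2Na fed-batch, fructose, air, phosphate-buffered mineral medium, pH 7, 30 °C; then pH 3, 0 °C, EtOAc extraction
Reagents that add atoms: dioxygen, O=O
Why: The Rieske-type benzoate 1,2-dioxygenase binds benzoate through its carboxylate beside a mononuclear non-heme iron centre which, in the divalent state and supplied with two electrons from NADH, activates O2 and transfers both oxygen atoms to one face of the C1–C6 edge, forming C1–O and C6–O and leaving the C2=C3–C4=C5 diene. The closest small-reagent reaction type is the syn-dihydroxylation of an alkene by osmium tetroxide, but no such reagent dearomatises a benzoate, whereas the whole-cell transformation is established for this substrate class. No ring is closed; the arene ring simply becomes the cyclohexadiene. The two new stereocentres (C1 with OH β and carboxyl α, C6 with OH β) are cis because both oxygens come from one metal-bound O2, and their absolute sense is fixed by the chiral active site. The step needs ipso,ortho regioselectivity, face selectivity and enantioselectivity, and all three follow from the carboxylate anchoring the flat substrate in a single orientation. The diol should accumulate because the strain lacks the dehydrogenase that would re-aromatise it.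

Step 2
Reactants: 2 (1S,2R)-1,2-dihydroxycyclohexa-3,5-diene-1-carboxylic acid
Product: 3 4β,5β-epoxy-1β,6β-dihydroxycyclohex-2-ene-1α-carboxylic acid
Conditions: mCPBA (1.1 equiv), EtOAc, 23 °C
Reagents that add atoms: mCPBA (3-chloroperoxybenzoic acid), O=C(OO)c1cccc(Cl)c1
Why: Henbest-type hydroxyl-directed peracid epoxidation, in which the secondary allylic C6 hydroxyl hydrogen-bonds the peracid and delivers oxygen to the β face of C4=C5, while C2=C3, next to the carboxyl-bearing C1 and guided only by a tertiary hydroxyl, should react more slowly, as is known for this diene acid.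

Step 3
Reactants: 3 4β,5β-epoxy-1β,6β-dihydroxycyclohex-2-ene-1α-carboxylic acid
Product: 4 methyl 4β,5β-epoxy-1β,6β-dihydroxycyclohex-2-ene-1α-carboxylate
Conditions: TMSCHN2 (2 M in hexanes), MeOH/toluene 1:3, 0 → 23 °C
Reagents that add atoms: trimethylsilyldiazomethane, C[Si](C)(C)C=[N+]=[N-]
Why: O-Methylation of a carboxylic acid by a diazoalkane under neutral conditions should leave the vinyl epoxide, both hydroxyls and all stereocentres untouched.

Step 4
Reactants: 4 methyl 4β,5β-epoxy-1β,6β-dihydroxycyclohex-2-ene-1α-carboxylate
Product: 6 1α-hydroxymethyl-4β,5β-epoxycyclohex-2-ene-1β,6β-diol, via hydroxy aldehyde 5 (not isolated)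
Conditions: NaBH4 (3 equiv), MeOH, 0 → 23 °C
Reagents that add atoms: none
Why: Borohydride reduction of an α-hydroxy ester, which the neighbouring hydroxyls activate toward hydride delivery, should proceed through the aldehyde to the primary alcohol without touching the isolated alkene or the epoxide, and no stereocentre changes.

Step 5
Reactants: 6 1α-hydroxymethyl-4β,5β-epoxycyclohex-2-ene-1β,6β-diol; 7 benzoyl chloride
Product: 8 1α-benzoyloxymethyl-4β,5β-epoxycyclohex-2-ene-1β,6β-diol
Conditions: BzCl (1.05 equiv), 2,4,6-collidine, CH2Cl2, −40 → 0 °C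
Reagents that add atoms: benzoyl chloride (7), O=C(Cl)c1ccccc1
Why: Chemoselective acylation, in which an acid chloride with a hindered pyridine base at low temperature should esterify the primary C7 hydroxyl in preference to the secondary C6 hydroxyl (flanked by the quaternary carbon and the epoxide) and the tertiary C1 hydroxyl.

Step 6
Reactants: 8 1α-benzoyloxymethyl-4β,5β-epoxycyclohex-2-ene-1β,6β-diol
Product: 9 1α-benzoyloxymethyl-2β,3β:4β,5β-diepoxycyclohexane-1β,6β-diol
Conditions: mCPBA (1.5 equiv), Na2HPO4, CH2Cl2, 0 → 23 °C
Reagents that add atoms: mCPBA (3-chloroperoxybenzoic acid), O=C(OO)c1cccc(Cl)c1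
Why: A second Henbest epoxidation, in which the tertiary allylic C1 hydroxyl (supported by the homoallylic C6 hydroxyl, also β) should place oxygen on the β face of C2=C3, whose α face is further screened by the C1 CH2OBz group; C2 and C3 must be set here because after the transposition the two ring alkenes would be mirror images of each other.

Step 7
Reactants: 9 1α-benzoyloxymethyl-2β,3β:4β,5β-diepoxycyclohexane-1β,6β-diol
Product: 10 1α-benzoyloxymethyl-2β,3β:4β,5β-diepoxy-1β-hydroxycyclohexan-6-one
Conditions: IBX (2 equiv), DMSO, 23 °C
Reagents that add atoms: none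
Why: Hypervalent-iodine oxidation of a secondary alcohol, for which IBX is chosen because it turns secondary/tertiary 1,2-diols into α-hydroxy ketones without glycol cleavage and tolerates epoxides and esters; the C6 stereocentre is erased on purpose.

Step 8
Reactants: 10 1α-benzoyloxymethyl-2β,3β:4β,5β-diepoxy-1β-hydroxycyclohexan-6-one
Product: 13 1α-benzoyloxymethyl-2β,3β-epoxycyclohex-5-ene-1β,4β-diol, via epoxy hydrazone 11 (not isolated), via alkenyl diazene 12 (not isolated)
Conditions: N2H4·H2O (2.5 equiv), AcOH (0.5 equiv), MeOH, 0 → 23 °C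
Reagents that add atoms: none
Why: Wharton transposition, in which the hydrazone of the α,β-epoxy ketone opens the adjoining C5–O bond to an alkenyl diazene that loses N2, leaving C5=C6 and the former epoxide oxygen as the C4 hydroxyl, still β because the C4–O bond is never broken.

Step 9
Reactants: 13 1α-benzoyloxymethyl-2β,3β-epoxycyclohex-5-ene-1β,4β-diol; 1 benzoic acid
Product: 14 1α-benzoyloxymethyl-3α-benzoyloxycyclohex-5-en-1β,2β,4β-triol (target; 1S,2S,3R,4S in this numbering)
Conditions: Ti(OiPr)4 (1.5 equiv), PhCO2H (2 equiv), CH2Cl2, 23 °C; aq. tartaric acid work-up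
Reagents that add atoms: benzoic acid (1), OC(=O)c1ccccc1
Why: Ti(OiPr)4-mediated opening of a 2,3-epoxy alcohol by a carboxylic acid at the carbon remote from the carbinol, in which the C1 alkoxide and the epoxide oxygen are held on titanium on the β face and benzoate should attack C3 from the α face with SN2 inversion (C3 α-OBz, C2 β-OH), C2 being a neopentyl-type centre shielded by the quaternary C1 and its α CH2OBz group.

**Compound list**

1 | benzoic acid | OC(=O)c1ccccc1 | starting material
2 | (1S,2R)-1,2-dihydroxycyclohexa-3,5-diene-1-carboxylic acid (1β,6β-diol, 1α-CO2H, 2,4-diene in target numbering) | OC(=O)[C@]1(O)C=CC=C[C@H]1O | intermediate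
3 | 4β,5β-epoxy-1β,6β-dihydroxycyclohex-2-ene-1α-carboxylic acid | OC(=O)[C@@]1(O)[C@H](O)[C@@H]2O[C@@H]2C=C1 | intermediate
4 | methyl 4β,5β-epoxy-1β,6β-dihydroxycyclohex-2-ene-1α-carboxylate | COC(=O)[C@@]1(O)[C@H](O)[C@@H]2O[C@@H]2C=C1 | intermediate
5 | 4β,5β-epoxy-1β,6β-dihydroxycyclohex-2-ene-1α-carbaldehyde (formed in the flask in step 4, not isolated) | O=C[C@@]1(O)[C@H](O)[C@@H]2O[C@@H]2C=C1 | intermediate
6 | 1α-hydroxymethyl-4β,5β-epoxycyclohex-2-ene-1β,6β-diol | OC[C@@]1(O)[C@H](O)[C@@H]2O[C@@H]2C=C1 | intermediate
7 | benzoyl chloride | O=C(Cl)c1ccccc1 | starting material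
8 | 1α-benzoyloxymethyl-4β,5β-epoxycyclohex-2-ene-1β,6β-diol | O=C(OC[C@@]1(O)[C@H](O)[C@@H]2O[C@@H]2C=C1)c1ccccc1 | intermediate
9 | 1α-benzoyloxymethyl-2β,3β:4β,5β-diepoxycyclohexane-1β,6β-diol | O=C(OC[C@@]1(O)[C@H](O)[C@@H]2O[C@@H]2[C@@H]3O[C@H]13)c1ccccc1 | intermediate
10 | 1α-benzoyloxymethyl-2β,3β:4β,5β-diepoxy-1β-hydroxycyclohexan-6-one | O=C(OC[C@@]1(O)C(=O)[C@@H]2O[C@@H]2[C@@H]3O[C@H]13)c1ccccc1 | intermediate
11 | C6 hydrazone of 10 (formed in the flask in step 8, not isolated; C=N geometry not defined) | O=C(OC[C@@]1(O)C(=NN)[C@@H]2O[C@@H]2[C@@H]3O[C@H]13)c1ccccc1 | intermediate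
12 | 1α-benzoyloxymethyl-6-diazenyl-2β,3β-epoxycyclohex-5-ene-1β,4β-diol (formed in the flask in step 8, not isolated) | O=C(OC[C@@]1(O)C(N=N)=C[C@H](O)[C@@H]2O[C@H]12)c1ccccc1 | intermediate
13 | 1α-benzoyloxymethyl-2β,3β-epoxycyclohex-5-ene-1β,4β-diol | O=C(OC[C@@]1(O)C=C[C@H](O)[C@@H]2O[C@H]12)c1ccccc1 | intermediate
14 | 1α-benzoyloxymethyl-3α-benzoyloxycyclohex-5-en-1β,2β,4β-triol | O=C(OC[C@@]1(O)C=C[C@H](O)[C@@H](OC(=O)c2ccccc2)[C@@H]1O)c1ccccc1 | target

**Step count**

Total: 9 steps. Longest linear sequence: 9 steps, from benzoic acid (1) to 14.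

**Steps most likely to fail**

Step 6. The second oxygen may be delivered to the α face, because the dipole of the existing 4β,5β-epoxide opposes a syn approach of the peracid. A slow reaction may also let the acid by-product open the vinyl epoxide. The fallback sets out from 8 and reverses the roles of electrophile and oxygen. N-Bromosuccinimide in buffered THF/water at 0 °C should form the bromonium ion on the α face, anti to the β oxygen functions, and water should open it from the β face. This should give the trans-bromohydrin 1α-benzoyloxymethyl-2α-bromo-4β,5β-epoxycyclohexane-1β,3β,6β-triol F1, possibly with its regioisomer 1α-benzoyloxymethyl-3α-bromo-4β,5β-epoxycyclohexane-1β,2β,6β-triol F2. Both should close with DBU in CH2Cl2 to the same 2β,3β-epoxide, so the sequence comes back to the route at 9. The facial preference that would defeat direct epoxidation now works for the route, since the epoxide oxygen ends up anti to the electrophile.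

Step 8. Hydrazine may cleave the C7 benzoate or attack the 2β,3β-epoxide, and the hindered epoxy hydrazone next to the quaternary carbon may form slowly or stray from the diazene pathway. The fallback sets out from 9, avoids the ketone 10 and hydrazine altogether, and uses a radical fragmentation of Barton–McCombie type. 1,1'-Thiocarbonyldiimidazole in CH2Cl2 at 23 °C should acylate only the secondary C6 hydroxyl, the tertiary one staying free at this temperature, to give 1α-benzoyloxymethyl-2β,3β:4β,5β-diepoxy-6β-(imidazol-1-ylthiocarbonyloxy)cyclohexan-1β-ol F3. Bu3SnH with AIBN in toluene at 80 °C should then generate the C6 radical, which opens the adjoining C5–O bond (oxiranylcarbinyl radical fragmentation). The resulting C4 alkoxy radical takes a hydrogen atom from Bu3SnH, and the sequence comes back to the route at 13.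

Step 9. Regiocontrol in the ring opening may be lost if titanium bound to the C4 alkoxide instead of the C1 alkoxide steers benzoate to C2, and the new benzoate may migrate to a neighbouring hydroxyl. The fallback sets out from 13 and removes the competing chelation site. TBSCl and imidazole in DMF should silylate only the secondary C4 hydroxyl to give 1α-benzoyloxymethyl-4β-(tert-butyldimethylsilyloxy)-2β,3β-epoxycyclohex-5-en-1β-ol F4. The same Ti(OiPr)4/PhCO2H opening, now guided by the C1 hydroxyl alone, should give 1α-benzoyloxymethyl-3α-benzoyloxy-4β-(tert-butyldimethylsilyloxy)cyclohex-5-ene-1β,2β-diol F5. HF·pyridine in THF at 0 °C, chosen over a basic fluoride source to avoid benzoyl migration, should remove the silyl group, and the sequence comes back to the route at 14.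

**Further compounds**

F1 | step 6 | 1α-benzoyloxymethyl-2α-bromo-4β,5β-epoxycyclohexane-1β,3β,6β-triol | O=C(OC[C@@]1(O)[C@H](O)[C@@H]2O[C@@H]2[C@H](O)[C@H]1Br)c1ccccc1
F2 | step 6 | 1α-benzoyloxymethyl-3α-bromo-4β,5β-epoxycyclohexane-1β,2β,6β-triol | O=C(OC[C@@]1(O)[C@H](O)[C@@H]2O[C@@H]2[C@@H](Br)[C@@H]1O)c1ccccc1
F3 | step 8 | 1α-benzoyloxymethyl-2β,3β:4β,5β-diepoxy-6β-(imidazol-1-ylthiocarbonyloxy)cyclohexan-1β-ol | O=C(OC[C@@]1(O)[C@H](OC(=S)n4ccnc4)[C@@H]2O[C@@H]2[C@@H]3O[C@H]13)c1ccccc1
F4 | step 9 | 1α-benzoyloxymethyl-4β-(tert-butyldimethylsilyloxy)-2β,3β-epoxycyclohex-5-en-1β-ol | O=C(OC[C@@]1(O)C=C[C@H](O[Si](C)(C)C(C)(C)C)[C@@H]2O[C@H]12)c1ccccc1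
F5 | step 9 | 1α-benzoyloxymethyl-3α-benzoyloxy-4β-(tert-butyldimethylsilyloxy)cyclohex-5-ene-1β,2β-diol | O=C(OC[C@@]1(O)C=C[C@H](O[Si](C)(C)C(C)(C)C)[C@@H](OC(=O)c2ccccc2)[C@@H]1O)c1ccccc1
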